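The numbers in the tables are simulated for an exercise; the scatter is artificial.

The constants of this chemistry are hidden from me, so I start from one constant I can read off the runs.

| flask | starting material | partner | temperature | remark | time |
|---|---|---|---|---|---|
| midnight | 0.015 M | 0.95 equiv | 90 °C | run made earlier |  |
| summer | 0.0075 M | 0.95 equiv | 90 °C | run made earlier |  |
| cedar | 0.015 M (fed, over 15 min) | 0.950 equiv | 90 °C | all else is in the flask from the start; the feed brings no volume worth counting | 40 min |
| oak | 0.015 M | 0.950 equiv (fed, over 15 min) |  | the addition at 70 °C, then warmed to 90 °C; the feed brings no volume worth counting | 40 min |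
| birch | 0.015 M | 0.950 equiv | 90 °C | everything together at the start | 40 min |
| elm | 0.015 M | 0.950 equiv (fed, over 15 min) | 90 °C | all else is in the flask from the start; the feed brings no volume worth counting | 40 min |

| run | time / min | first product / % | double product / % |
|---|---|---|---|
| midnight | 5.00 | 24 | 4 |
| midnight | 10.0 | 22 | 7 |
| midnight | 15.0 | 20 | 8 |
| midnight | 20.0 | 16 | 11 |
| midnight | 25.0 | 10 | 13 |
| summer | 1.50 | 7 | 1 |
| summer | 3.00 | 13 | 0 |
| summer | 5.00 | 13 | 0 |
| summer | 6.00 | 18 | 1 |
| summer | 8.00 | 19 | 1 |

(scatter of a reading: 1.5 percentage points)

- the best flask by share of first product in first product plus double product; "all alike" if 1.5 percentage points covers them all (cedar / oak / birch / elm / all alike)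
- share of first product in first product plus double product at the end, cedar
- share of first product in first product plus double product at the end, oak
- share of first product in first product plus double product at the end, birch
- share of first product in first product plus double product at the end, elm

- the earlier runs do not show what temperature does; that part of a forecast is a guess

Birch has the charges and temperature of midnight, so birch is midnight left longer. My bench rule is that, past its peak, the first product loses equal fractions in equal times, a pseudo-first-order fall. Its half-life, read from the first and last midnight readings, is the number I carry 15.8 min. I start from the last reading. I reckon just the increment of the double product, and as an assumption of my own I let it keep the net ratio read between those two readings, double product gained per first product lost.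

[first product], birch, at 40 min: 5.19%

net ratio, as read: 0.643

[double product], birch, at 40 min: 16.1%

share, birch: 24.4%

The border is the feed. The rule needs making to be over, but cedar, elm and oak take 15 min to receive their charge, and that is 0.949 of a half-life. For them I keep a count instead. After the feed they have 1.58 half-lives left, fewer than the 2.21 birch has after its first reading. So I place their shares above birch and give them no number.

The forecast names cedar, with cedar 68%, oak 38%, birch 20% and elm 32%, on the ground that “Cedar feeds starting material into dying partner”. Its birch lies below mine.

The flasks give oak as the best: cedar 36.2%, oak 45.4%, birch 27.6%, elm 40.1%.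

    starting material + partner → first product + by-product (k = 0.130 M⁻¹ s⁻¹, Ea = 75.0 kJ mol⁻¹)
    starting material + partner → other mono adduct + by-product (k = 0.00900 M⁻¹ s⁻¹, Ea = 60.0 kJ mol⁻¹)
    partner + first product → double product + by-product (k = 0.0650 M⁻¹ s⁻¹, Ea = 66.0 kJ mol⁻¹)
    partner + other mono adduct → double product + by-product (k = 0.110 M⁻¹ s⁻¹, Ea = 55.0 kJ mol⁻¹)
    first product → over-reaction product (k = 0.00160 s⁻¹, Ea = 100 kJ mol⁻¹)
    (constants at 90 °C)

On birch, 15.8 min put the first product at 5.19%, and the flask holds 4.86%. The double product stands at 12.8%, not my 16.1%, so the share is 27.6% against my 24.4%. The neighbour is birch read at 60.0 min. The same reckoning gives first product 2.16%, double product 18.0% and share 10.7%. That flask holds first product 1.87% and double product 13.3%, its over-reaction product has risen from 54.2% to 60.1%, and its share is 12.3%.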